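Everything rests on cutting the C3–C4 bond of ring A. (R)-Carvone supplies ring B (C5–C10) together with the C17 methyl and, as its isopropenyl carbon, C4. The key step exploits the gem-dimethyl carbon C4 next to the oxygenated C3: hydrogen-atom transfer to the isopropenyl CH2 gives the tertiary C4 radical, which adds to the C3 aldehyde. One operation closes ring A, completes the gem-dimethyl group and sets the 3β-carbinol on a ring fusion already fixed at C5 and C10. The precursor is a carvone-derived cyclohexenone with the isopropenyl group on C5 and, trans to it on quaternary C10, a 3-oxopropyl chain; its C7=C8–C9=O enone afterwards anchors the side chain and O7.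

Key step: step 5

Remark: labdane numbering is used for the decalin compounds, with α as the face opposite the C10 methyl; the C11–C15 unit is taken from methyl (R)-3-methylglutarate, assumed to be commercially available, because its five-carbon chain already fits and a citronellol chain would carry one carbon too many.

Step 1
Reactants: 1 (R)-carvone; 2 iodomethane
Product: 4 (5R)-2,6-dimethyl-5-(prop-1-en-2-yl)cyclohex-2-en-1-one (6-methylcarvone as C6 epimer mixture), via lithium enolate 3 (not isolated)
Conditions: LiN(iPr)2 (1.05 equiv), THF, −78 °C; then MeI, −78 → 0 °C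
Reagents that add atoms: iodomethane (2), CI; LiN(iPr)2, [Li]N(C(C)C)C(C)C (lithium only in 3)
Why: Kinetic α′-deprotonation at the ring CH2 next to the carbonyl gives the cross-conjugated enolate, which is C-methylated (enolate alkylation); the new centre is erased again in step 2, so its configuration does not matter.

Step 2
Reactants: 4 6-methylcarvone; 5 allyl bromide
Product: 7 (5S,6S)-2,6-dimethyl-6-(prop-2-en-1-yl)-5-(prop-1-en-2-yl)cyclohex-2-en-1-one (allyl trans to isopropenyl), via lithium enolate 6 (not isolated)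
Conditions: LiN(iPr)2 (1.1 equiv), THF, −78 → 0 °C; then allyl bromide, DMPU, −78 °C → rt
Reagents that add atoms: allyl bromide (5), C=CCBr; LiN(iPr)2, [Li]N(C(C)C)C(C)C (lithium only in 6)
Why: Alkylation of the tetrasubstituted enolate with the reactive allylic halide should occur on the face anti to the neighbouring isopropenyl group, which sets the quaternary centre (future C10) with methyl cis and the three-carbon arm trans to isopropenyl.

Step 3
Reactants: 7 allyl ketone
Product: 9 (5S,6S)-6-(3-hydroxypropyl)-2,6-dimethyl-5-(prop-1-en-2-yl)cyclohex-2-en-1-one, via alkyldisiamylborane 8 (not isolated)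
Conditions: Sia2BH (1.3 equiv, from BH3·SMe2 and 2-methylbut-2-ene, THF, 0 °C), THF, 0 °C; then 30% H2O2, 3 M aq. NaOAc, 0 °C → rt
Reagents that add atoms: hydrogen peroxide, OO; bis(3-methylbutan-2-yl)borane, CC(C)C(C)BC(C)C(C)C (boron and siamyl groups only in 8)
Why: Hydroboration–oxidation with a bulky dialkylborane selects the monosubstituted allyl terminus over the hindered 1,1-disubstituted isopropenyl group and the conjugated, α-quaternary ketone, and the acetate-buffered peroxide oxidises the C–B bond without Weitz–Scheffer epoxidation of the enone; no stereocentre is formed.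

Step 4
Reactants: 9 primary alcohol
Product: 10 3-[(1S,6S)-1,3-dimethyl-2-oxo-6-(prop-1-en-2-yl)cyclohex-3-en-1-yl]propanal
Conditions: TEMPO (10 mol%), PhI(OAc)2 (1.1 equiv), CH2Cl2, rt
Reagents that add atoms: none
Why: Oxoammonium-catalysed oxidation of a primary alcohol stops at the aldehyde in the absence of water and leaves both alkenes and the enone untouched.

Step 5
Reactants: 10 keto aldehyde
Product: 11 (4aS,6S,8aS)-6-hydroxy-2,5,5,8a-tetramethyl-4a,5,6,7,8,8a-hexahydronaphthalen-1(4H)-one (trans-fused 3β-hydroxy-7-en-9-one in labdane numbering)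
Conditions: Fe(acac)3 (30 mol%), PhSiH3 (2.5 equiv), EtOH (0.03 M), 60 °C
Reagents that add atoms: none
Why: A trivalent iron hydride formed from Fe(acac)3, PhSiH3 and ethanol transfers a hydrogen atom to the terminal CH2 of the isopropenyl group, so that C4 becomes a tertiary radical that already carries both methyl groups. This radical adds to the aldehyde carbon C3 and the alkoxy radical is reduced to the alcohol (by divalent iron and ethanol or by the silane); the closest known reaction type is the iron-hydride-initiated reductive radical cyclisation of alkenes onto carbonyl groups. Ring A closes in the 6-exo-trig mode through a chair-like transition state. The only new stereocentre, C3, is controlled by that chair, in which the carbonyl oxygen sits pseudo-equatorial, away from the axial hydrogens on C1 and C5, and reversible addition (β-scission of the alkoxy radical) should favour the same equatorial 3β-oxygen. The trans ring fusion is not at stake, since C5 and C10 are set beforehand and hold C4 and the chain trans-diequatorial. The step needs hydrogen-atom transfer to the isopropenyl alkene alone and ring closure before the radical is reduced: the C7=C8 alkene, conjugated to the ketone and trisubstituted, reacts far more slowly with the metal hydride, the C4 radical can reach no enone carbon in a feasible ring size, and the quaternary C10 keeps the aldehyde close.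

Step 6
Reactants: 11 hydroxy enone
Product: 12 (4aS,6S,8aS)-6-[(tert-butyldimethylsilyl)oxy]-2,5,5,8a-tetramethyl-4a,5,6,7,8,8a-hexahydronaphthalen-1(4H)-one
Conditions: TBSOTf (1.3 equiv), 2,6-lutidine, CH2Cl2, 0 °C
Reagents that add atoms: tert-butyldimethylsilyl trifluoromethanesulfonate, CC(C)(C)[Si](C)(C)OS(=O)(=O)C(F)(F)F
Why: Silylation of the hindered neopentyl 3β-alcohol with the silyl triflate protects O3 against the organometallic reagent of step 11 and the hexavalent chromium oxidant of step 12.

Step 7
Reactants: 13 methyl (R)-3-methylglutarate [(3R)-5-methoxy-3-methyl-5-oxopentanoic acid]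
Product: 14 methyl (3R)-5-hydroxy-3-methylpentanoate
Conditions: BH3·SMe2 (1.1 equiv), THF, −10 °C → rt; MeOH quench
Reagents that add atoms: none
Why: Borane reduces the free carboxylic acid through its acyloxyborane much faster than the methyl ester, which differentiates the two arms without touching the stereocentre (future C13).

Step 8
Reactants: 14 hydroxy ester
Product: 15 methyl (3R)-5-[(tert-butyldimethylsilyl)oxy]-3-methylpentanoate
Conditions: TBSCl, imidazole, CH2Cl2, 0 °C → rt
Reagents that add atoms: tert-butyldimethylsilyl chloride, CC(C)(C)[Si](C)(C)Cl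
Why: Standard silylation of the primary alcohol prevents lactonisation and masks the future C15 oxygen.

Step 9
Reactants: 15 silyloxy ester
Product: 16 (3S)-5-[(tert-butyldimethylsilyl)oxy]-3-methylpentan-1-ol
Conditions: LiAlH4, THF, 0 °C
Reagents that add atoms: none
Why: Hydride reduction of the ester to the primary alcohol leaves the silyl ether and the stereocentre intact.

Step 10
Reactants: 16 alcohol
Product: 17 tert-butyl{[(3R)-5-iodo-3-methylpentyl]oxy}dimethylsilane
Conditions: I2, PPh3, imidazole, CH2Cl2, 0 °C → rt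
Reagents that add atoms: iodine, II
Why: Appel-type iodination proceeds by SN2 displacement at the primary carbon, remote from the stereocentre.

Step 11
Reactants: 17 iodide; 12 silyloxy enone
Product: 20 (13S)-3β,15-bis(tert-butyldimethylsilyloxy)labd-7-en-9-ol (C9 epimers), via alkyllithium 18 (not isolated), via alkylcerium dichloride 19 (not isolated)
Conditions: 17, t-BuLi (2.1 equiv), Et2O, −78 °C; transfer onto CeCl3 (anhydrous, 1.3 equiv), THF, −78 °C; then 12, −78 → −20 °C; aq. NH4Cl
Reagents that add atoms: t-BuLi, [Li]C(C)(C)C (lithium only in 18); CeCl3, Cl[Ce](Cl)Cl (cerium and chloride only in 19)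
Why: Iodine–lithium exchange and transmetallation give a weakly basic but strongly nucleophilic organocerium reagent, which should add 1,2 to the hindered conjugated C9 carbonyl without γ-deprotonation; the configuration of the C9 carbinol is irrelevant because C9 becomes sp2 in step 12.

Step 12
Reactants: 20 tertiary allylic alcohol
Product: 21 (13S)-3β,15-bis(tert-butyldimethylsilyloxy)labd-8-en-7-one
Conditions: [C5H5NH][CrO3Cl] (pyridinium chlorochromate, 3 equiv), 4 Å MS, CH2Cl2, rt
Reagents that add atoms: pyridinium chlorochromate, [O-][Cr](=O)(=O)Cl.c1cc[nH+]cc1 (supplies the C7 oxygen)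
Why: Babler–Dauben oxidative transposition, in which the tertiary chromate ester undergoes a [3,3] shift to the C7 chromate and hexavalent chromium then oxidises C7 to the enone carbonyl; silyl ethers tolerate the reagent.

Step 13
Reactants: 21 transposed enone
Product: 23 (13S)-3β,15-bis(tert-butyldimethylsilyloxy)labd-7-en-7-yl trifluoromethanesulfonate (9α-H), via lithium enolate 22 (not isolated)
Conditions: Li (2.5 equiv), NH3(l)/THF, t-BuOH (1.0 equiv), −78 °C; isoprene; NH3 evaporated; PhNTf2 (1.5 equiv), THF, 0 °C → rt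
Reagents that add atoms: N-phenylbis(trifluoromethanesulfonimide), O=S(=O)(N(c1ccccc1)S(=O)(=O)C(F)(F)F)C(F)(F)F; lithium, [Li] (only in 22)
Why: Dissolving-metal reduction of the enone protonates the β-carbon C9 axially on the α face (anti to the C10 methyl), which sets 9α-H with the side chain equatorial, and the regiospecific C7–C8 enolate is then O-triflated.

Step 14
Reactants: 23 enol triflate
Product: 24 (13S)-3β,15-bis(tert-butyldimethylsilyloxy)labd-7-ene
Conditions: Pd(OAc)2 (5 mol%), PPh3 (10 mol%), HCO2H (2 equiv), Bu3N (3 equiv), DMF, 60 °C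
Reagents that add atoms: none
Why: Zerovalent palladium formed in the flask inserts into the C–OTf bond, formate delivers hydride with loss of CO2, and reductive elimination gives the alkene with the double bond fixed at C7=C8.

Step 15
Reactants: 24 7-ene
Product: 25 (13S)-7α,8α-epoxy-3β,15-bis(tert-butyldimethylsilyloxy)labdane
Conditions: mCPBA (1.2 equiv), NaHCO3, CH2Cl2, 0 °C
Reagents that add atoms: 3-chloroperoxybenzoic acid, OOC(=O)c1cccc(Cl)c1
Why: Prilezhaev epoxidation should take place on the α face because the axial C10 methyl shields the β face of C8, which sets C7 and C8 and places the C7 oxygen α as in the target.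

Step 16
Reactants: 25 epoxide
Product: 26 (13S)-3β,15-bis(tert-butyldimethylsilyloxy)labd-8(17)-en-7α-ol
Conditions: Al(OiPr)3 (3 equiv), toluene, 110 °C
Reagents that add atoms: none
Why: Aluminium-alkoxide-mediated isomerisation of an epoxide to an allylic alcohol, in which the metal activates the tertiary C8–O bond and an alkoxide ligand removes a proton from the unhindered C17 methyl in a cyclic syn transition state, gives the exocyclic alkene while the C7–O bond and its α configuration are untouched.

Step 17
Reactants: 26 allylic alcohol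
Product: 27 (13S)-7α-acetoxy-3β,15-bis(tert-butyldimethylsilyloxy)labd-8(17)-ene
Conditions: Ac2O, DMAP (cat.), pyridine, CH2Cl2, rt
Reagents that add atoms: acetic anhydride, CC(=O)OC(C)=O
Why: Nucleophilic-catalysed acylation of the axial secondary allylic alcohol proceeds with retention at C7 and protects it before the C15 oxidation.

Step 18
Reactants: 27 acetate bis(silyl ether)
Product: 28 (13S)-7α-acetoxylabd-8(17)-ene-3β,15-diol
Conditions: 48% aq. HF, MeCN/THF, rt
Reagents that add atoms: none
Why: Fluoride-driven Si–O cleavage removes both silyl groups, including the hindered one on O3, under conditions that leave the acetate and the allylic system alone.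

Step 19
Reactants: 28 diol
Product: 30 (13S)-7α-acetoxy-3β-hydroxylabd-8(17)-en-15-oic acid, via aldehyde 29 (not isolated)
Conditions: TEMPO (20 mol%), PhI(OAc)2 (2.5 equiv), MeCN/H2O 1:1, rt
Reagents that add atoms: water, O
Why: The sterically demanding oxoammonium oxidant selects the primary C15 alcohol over the neopentyl 3β-alcohol, and in water the aldehyde hydrate is oxidised on to the carboxylic acid.

Step 20
Reactants: 30 hydroxy acid
Product: 32 (13S)-3β,7α-diacetoxylabd-8(17)-en-15-oic acid (target CNP0169875.1), via mixed anhydride 31 (not isolated)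
Conditions: Ac2O (3 equiv), DMAP (cat.), pyridine, rt; then H2O/THF, rt
Reagents that add atoms: acetic anhydride, CC(=O)OC(C)=O; water, O (may supply one carboxyl oxygen when 31 is hydrolysed)
Why: Acylation of the equatorial 3β-alcohol with retention completes the diacetate, and the C15 mixed anhydride that forms in passing is hydrolysed back to the acid by the aqueous stir while the two acetates stay intact.

Compound list
1 | (R)-carvone | CC1=CC[C@H](CC1=O)C(C)=C | starting material
2 | iodomethane | CI | starting material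
3 | lithium enolate of 1 (O-lithio cross-conjugated dienolate) | CC1=CC[C@@H](C(C)=C)C=C1O[Li] | intermediate
4 | (5R)-2,6-dimethyl-5-(prop-1-en-2-yl)cyclohex-2-en-1-one, C6 epimer mixture | CC1=CC[C@@H](C(C)=C)C(C)C1=O | intermediate
5 | allyl bromide | C=CCBr | starting material
6 | lithium enolate of 4 | CC1=CC[C@@H](C(C)=C)C(C)=C1O[Li] | intermediate
7 | (5S,6S)-2,6-dimethyl-6-(prop-2-en-1-yl)-5-(prop-1-en-2-yl)cyclohex-2-en-1-one | CC1=CC[C@@H](C(C)=C)[C@](C)(CC=C)C1=O | intermediate
8 | B-alkyl bis(3-methylbutan-2-yl)borane from 7 | CC1=CC[C@@H](C(C)=C)[C@](C)(CCCB(C(C)C(C)C)C(C)C(C)C)C1=O | intermediate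
9 | (5S,6S)-6-(3-hydroxypropyl)-2,6-dimethyl-5-(prop-1-en-2-yl)cyclohex-2-en-1-one | CC1=CC[C@@H](C(C)=C)[C@](C)(CCCO)C1=O | intermediate
10 | 3-[(1S,6S)-1,3-dimethyl-2-oxo-6-(prop-1-en-2-yl)cyclohex-3-en-1-yl]propanal | CC1=CC[C@@H](C(C)=C)[C@](C)(CCC=O)C1=O | intermediate
11 | (4aS,6S,8aS)-6-hydroxy-2,5,5,8a-tetramethyl-4a,5,6,7,8,8a-hexahydronaphthalen-1(4H)-one | CC1=CC[C@H]2C(C)(C)[C@@H](O)CC[C@]2(C)C1=O | intermediate
12 | tert-butyldimethylsilyl ether of 11 | CC1=CC[C@H]2C(C)(C)[C@@H](O[Si](C)(C)C(C)(C)C)CC[C@]2(C)C1=O | intermediate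
13 | methyl (R)-3-methylglutarate [(3R)-5-methoxy-3-methyl-5-oxopentanoic acid] | COC(=O)C[C@H](C)CC(=O)O | starting material
14 | methyl (3R)-5-hydroxy-3-methylpentanoate | COC(=O)C[C@H](C)CCO | intermediate
15 | methyl (3R)-5-[(tert-butyldimethylsilyl)oxy]-3-methylpentanoate | COC(=O)C[C@H](C)CCO[Si](C)(C)C(C)(C)C | intermediate
16 | (3S)-5-[(tert-butyldimethylsilyl)oxy]-3-methylpentan-1-ol | OCC[C@H](C)CCO[Si](C)(C)C(C)(C)C | intermediate
17 | tert-butyl{[(3R)-5-iodo-3-methylpentyl]oxy}dimethylsilane | ICC[C@H](C)CCO[Si](C)(C)C(C)(C)C | intermediate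
18 | alkyllithium from 17 (same configuration at the methyl-bearing carbon) | [Li]CC[C@H](C)CCO[Si](C)(C)C(C)(C)C | intermediate
19 | alkylcerium dichloride from 18 | Cl[Ce](Cl)CC[C@H](C)CCO[Si](C)(C)C(C)(C)C | intermediate
20 | (13S)-3β,15-bis(tert-butyldimethylsilyloxy)labd-7-en-9-ol, C9 epimers | CC1=CC[C@H]2C(C)(C)[C@@H](O[Si](C)(C)C(C)(C)C)CC[C@]2(C)C1(O)CC[C@H](C)CCO[Si](C)(C)C(C)(C)C | intermediate
21 | (13S)-3β,15-bis(tert-butyldimethylsilyloxy)labd-8-en-7-one | CC1=C(CC[C@H](C)CCO[Si](C)(C)C(C)(C)C)[C@@]2(C)CC[C@H](O[Si](C)(C)C(C)(C)C)C(C)(C)[C@@H]2CC1=O | intermediate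
22 | lithium C7–C8 enolate of the 9α-H ketone | CC1=C(O[Li])C[C@H]2C(C)(C)[C@@H](O[Si](C)(C)C(C)(C)C)CC[C@]2(C)[C@H]1CC[C@H](C)CCO[Si](C)(C)C(C)(C)C | intermediate
23 | (13S)-3β,15-bis(tert-butyldimethylsilyloxy)labd-7-en-7-yl trifluoromethanesulfonate | CC1=C(OS(=O)(=O)C(F)(F)F)C[C@H]2C(C)(C)[C@@H](O[Si](C)(C)C(C)(C)C)CC[C@]2(C)[C@H]1CC[C@H](C)CCO[Si](C)(C)C(C)(C)C | intermediate
24 | (13S)-3β,15-bis(tert-butyldimethylsilyloxy)labd-7-ene | CC1=CC[C@H]2C(C)(C)[C@@H](O[Si](C)(C)C(C)(C)C)CC[C@]2(C)[C@H]1CC[C@H](C)CCO[Si](C)(C)C(C)(C)C | intermediate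
25 | (13S)-7α,8α-epoxy-3β,15-bis(tert-butyldimethylsilyloxy)labdane | C[C@@]1(O2)[C@H]2C[C@H]3C(C)(C)[C@@H](O[Si](C)(C)C(C)(C)C)CC[C@]3(C)[C@H]1CC[C@H](C)CCO[Si](C)(C)C(C)(C)C | intermediate
26 | (13S)-3β,15-bis(tert-butyldimethylsilyloxy)labd-8(17)-en-7α-ol | C=C1[C@H](O)C[C@H]2C(C)(C)[C@@H](O[Si](C)(C)C(C)(C)C)CC[C@]2(C)[C@H]1CC[C@H](C)CCO[Si](C)(C)C(C)(C)C | intermediate
27 | (13S)-7α-acetoxy-3β,15-bis(tert-butyldimethylsilyloxy)labd-8(17)-ene | C=C1[C@H](OC(C)=O)C[C@H]2C(C)(C)[C@@H](O[Si](C)(C)C(C)(C)C)CC[C@]2(C)[C@H]1CC[C@H](C)CCO[Si](C)(C)C(C)(C)C | intermediate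
28 | (13S)-7α-acetoxylabd-8(17)-ene-3β,15-diol | C=C1[C@H](OC(C)=O)C[C@H]2C(C)(C)[C@@H](O)CC[C@]2(C)[C@H]1CC[C@H](C)CCO | intermediate
29 | (13S)-7α-acetoxy-3β-hydroxylabd-8(17)-en-15-al | C=C1[C@H](OC(C)=O)C[C@H]2C(C)(C)[C@@H](O)CC[C@]2(C)[C@H]1CC[C@H](C)CC=O | intermediate
30 | (13S)-7α-acetoxy-3β-hydroxylabd-8(17)-en-15-oic acid | C=C1[C@H](OC(C)=O)C[C@H]2C(C)(C)[C@@H](O)CC[C@]2(C)[C@H]1CC[C@H](C)CC(=O)O | intermediate
31 | mixed acetic anhydride of the target acid | C=C1[C@H](OC(C)=O)C[C@H]2C(C)(C)[C@@H](OC(C)=O)CC[C@]2(C)[C@H]1CC[C@H](C)CC(=O)OC(C)=O | intermediate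
32 | (13S)-3β,7α-diacetoxylabd-8(17)-en-15-oic acid, (3S,5R,7R,9R,10S,13S) | C=C1[C@H](OC(C)=O)C[C@H]2C(C)(C)[C@@H](OC(C)=O)CC[C@]2(C)[C@H]1CC[C@H](C)CC(=O)O | target

Total step count: 20 (16 on the main line, 4 for the side-chain iodide).
Longest linear sequence: 16 steps (steps 1–6 and 11–20, from (R)-carvone).

Steps most likely to fail

Step 5. The tertiary C4 radical may pick up a second hydrogen atom before it cyclises, the aldehyde may be consumed by acetalisation or hydrosilylation, the alkoxy radical may fragment back, and the facial selectivity at C3 may be low. The fallback sets out from alcohol 9 and returns at 11, and it does not depend on the facial selectivity of the radical addition.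
- HBr gas in CH2Cl2 at −20 °C adds in the Markovnikov sense to the isopropenyl group (as in the classical hydrobromination of carvone) and should give the tertiary bromide F1.
- TEMPO/PhI(OAc)2 oxidation, as in step 4, gives the bromo aldehyde F2.
- Slow addition of Bu3SnH with AIBN in benzene at 80 °C abstracts bromine, the same C4 radical closes 6-exo onto the aldehyde, and the stannane quenches the alkoxy radical. This gives the carbinol F3 as whatever C3 epimer mixture results.
- Dess–Martin oxidation converts F3 into the 3,9-dione F4.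
- NaBH4 in MeOH/CH2Cl2 at −78 °C should reduce the saturated C3 ketone by axial hydride delivery to the 3β-alcohol, while the conjugated and more hindered C9 ketone is left, which gives 11.

Step 13. Proton exchange, incomplete O-triflation or over-reduction may erode the regiospecific enolate trapping. The fallback sets out from 21, returns at 24 and replaces steps 13 and 14.
- Luche reduction (NaBH4, CeCl3·7H2O, MeOH, −40 °C) should deliver hydride axially on the α face and give the 7β-allylic alcohol F5.
- Acetic formic anhydride and pyridine give the allylic formate F6.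
- Pd(OAc)2/PBu3 in dioxane at rt to 60 °C effects the formate hydrogenolysis. Zerovalent palladium ionises the 7β-formate with inversion, so the metal sits on the α face. Hydride released from formate with loss of CO2 is then passed from palladium to the more substituted terminus C9 on that same face, which gives 24 with 9α-H.

Step 16. The alkoxide may abstract H9 instead of a C17 hydrogen (giving the 8-en-7α-ol), or the Lewis acid may trigger a hydride or alkyl shift of the epoxide to a carbonyl compound. The fallback sets out from 24, returns at 27 and replaces steps 15–17.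
- Upjohn dihydroxylation (OsO4 cat., N-methylmorpholine N-oxide, acetone/H2O) on the α face gives the 7α,8α-diol F7.
- Ac2O in pyridine without DMAP acetylates only the secondary 7-hydroxyl and gives the hydroxy acetate F8.
- SOCl2 in pyridine/CH2Cl2 at −40 °C dehydrates the tertiary, equatorial 8α-hydroxyl through its chlorosulfite. Only the C17 hydrogens can stand anti-periplanar to the equatorial leaving group, so the exocyclic alkene 27 should result.

Further compounds
F1 | step 5 | (5R,6S)-5-(2-bromopropan-2-yl)-6-(3-hydroxypropyl)-2,6-dimethylcyclohex-2-en-1-one | CC1=CC[C@@H](C(C)(C)Br)[C@](C)(CCCO)C1=O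
F2 | step 5 | 3-[(1S,6R)-6-(2-bromopropan-2-yl)-1,3-dimethyl-2-oxocyclohex-3-en-1-yl]propanal | CC1=CC[C@@H](C(C)(C)Br)[C@](C)(CCC=O)C1=O
F3 | step 5 | C3 epimer mixture of 11 (3-hydroxy-7-en-9-one) | CC1=CC[C@H]2C(C)(C)C(O)CC[C@]2(C)C1=O
F4 | step 5 | (4aS,8aS)-2,5,5,8a-tetramethyl-4a,7,8,8a-tetrahydronaphthalene-1,6(4H,5H)-dione (7-ene-3,9-dione) | CC1=CC[C@H]2C(C)(C)C(=O)CC[C@]2(C)C1=O
F5 | step 13 | (13S)-3β,15-bis(tert-butyldimethylsilyloxy)labd-8-en-7β-ol | CC1=C(CC[C@H](C)CCO[Si](C)(C)C(C)(C)C)[C@@]2(C)CC[C@H](O[Si](C)(C)C(C)(C)C)C(C)(C)[C@@H]2C[C@@H]1O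
F6 | step 13 | 7β-formate of F5 | CC1=C(CC[C@H](C)CCO[Si](C)(C)C(C)(C)C)[C@@]2(C)CC[C@H](O[Si](C)(C)C(C)(C)C)C(C)(C)[C@@H]2C[C@@H]1OC=O
F7 | step 16 | (13S)-3β,15-bis(tert-butyldimethylsilyloxy)labdane-7α,8α-diol | C[C@@]1(O)[C@H](O)C[C@H]2C(C)(C)[C@@H](O[Si](C)(C)C(C)(C)C)CC[C@]2(C)[C@H]1CC[C@H](C)CCO[Si](C)(C)C(C)(C)C
F8 | step 16 | (13S)-7α-acetoxy-3β,15-bis(tert-butyldimethylsilyloxy)labdan-8α-ol | C[C@@]1(O)[C@H](OC(C)=O)C[C@H]2C(C)(C)[C@@H](O[Si](C)(C)C(C)(C)C)CC[C@]2(C)[C@H]1CC[C@H](C)CCO[Si](C)(C)C(C)(C)C
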